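## Retrosynthetic overview

1. The target comes from a fully protected trans-2,3-diaryl-2,3-dihydrobenzofuran (MOM ethers on all phenols, silyl ether on the future formyl carbon) by desilylation, benzylic oxidation to the aldehyde and global MOM removal.
2. The dihydrofuran ring is the only ring made (the three benzene rings are bought). It is closed by an intermolecular Michael addition of a chiral benzylic sulfonium ylide (C2 plus ring B) to an ortho-quinone methide (ring A, C3 and ring C), forming C2–C3, followed by 5-exo SN2 closure of O1–C2.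
3. The ortho-quinone methide comes from a 2-[aryl(tosyl)methyl]phenol, made from a ring A salicylaldehyde and a ring C aryllithium.
4. The ring A salicylaldehyde comes from methyl 3,5-dihydroxybenzoate by bis-MOM protection, reduction, silylation, directed ortho-lithiation/formylation and selective mono-MOM cleavage.
5. The ylide comes from 4-hydroxybenzaldehyde (MOM ether, reduction, bromide) and isothiocineole made from (R)-limonene.

Assumption: the ylide from (1R,4R,5R)-isothiocineole is taken to deliver the 2S,3S series; if the sense of induction is the reverse, the mirror-image sulfide from (S)-limonene is used in the same steps.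

## Route

Step 1
Reactants: 1 methyl 3,5-dihydroxybenzoate
Product: 2 methyl 3,5-bis(methoxymethoxy)benzoate
Conditions: MOMCl (2.5 equiv), i-Pr2NEt, CH2Cl2, 0 °C to rt
Reagents that add atoms: chloromethyl methyl ether (MOMCl), COCCl
Why: Williamson-type O-alkylation of both phenols gives base-stable acetal ethers that later direct the ortho-lithiation and come off with mild acid.

Step 2
Reactants: 2 methyl 3,5-bis(methoxymethoxy)benzoate
Product: 3 [3,5-bis(methoxymethoxy)phenyl]methanol
Conditions: LiAlH4, THF, 0 °C; Fieser work-up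
Reagents that add atoms: none
Why: Hydride reduction of the ester leaves aryl MOM ethers untouched and brings this carbon to an oxidation level that tolerates organolithiums and, later, the sulfur ylide (which would epoxidise an aldehyde).

Step 3
Reactants: 3 [3,5-bis(methoxymethoxy)phenyl]methanol
Product: 4 tert-butyl{[3,5-bis(methoxymethoxy)phenyl]methoxy}diphenylsilane
Conditions: TBDPSCl, imidazole, DMF, rt
Reagents that add atoms: tert-butyl(chloro)diphenylsilane (TBDPSCl), CC(C)(C)[Si](Cl)(c1ccccc1)c1ccccc1
Why: Imidazole-promoted silylation gives the TBDPS ether, the most acid-stable of the common silyl ethers, so that it survives the acidic step 5.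

Step 4
Reactants: 4 tert-butyl{[3,5-bis(methoxymethoxy)phenyl]methoxy}diphenylsilane
Product: 6 4-{[tert-butyl(diphenyl)silyl]oxymethyl}-2,6-bis(methoxymethoxy)benzaldehyde, via aryllithium 5 (not isolated)
Conditions: n-BuLi, TMEDA, THF, 0 °C; then DMF, 0 °C to rt; aq NH4Cl
Reagents that add atoms: N,N-dimethylformamide (DMF), CN(C)C=O
Why: Directed ortho-metalation removes the proton flanked by the two OMOM groups selectively (cooperative chelation), and the aryllithium is formylated by DMF.

Step 5
Reactants: 6 4-{[tert-butyl(diphenyl)silyl]oxymethyl}-2,6-bis(methoxymethoxy)benzaldehyde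
Product: 7 4-{[tert-butyl(diphenyl)silyl]oxymethyl}-2-hydroxy-6-(methoxymethoxy)benzaldehyde
Conditions: 3 M aq HCl/THF (1:5), 20 °C, TLC control
Reagents that add atoms: none
Why: Acid-catalysed acetal hydrolysis stops after one MOM group because the freed phenol hydrogen-bonds to the aldehyde and deactivates the remaining ortho MOM ether, which differentiates the two ring A oxygens.

Step 6
Reactants: 8 5-bromobenzene-1,3-diol
Product: 9 1-bromo-3,5-bis(methoxymethoxy)benzene
Conditions: MOMCl (2.5 equiv), i-Pr2NEt, CH2Cl2, 0 °C to rt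
Reagents that add atoms: chloromethyl methyl ether (MOMCl), COCCl
Why: Williamson-type O-alkylation protects ring C with the same acid-labile group used elsewhere, so one final step frees all phenols.

Step 7
Reactants: 9 1-bromo-3,5-bis(methoxymethoxy)benzene; 7 4-{[tert-butyl(diphenyl)silyl]oxymethyl}-2-hydroxy-6-(methoxymethoxy)benzaldehyde
Product: 11 racemic 2-{[3,5-bis(methoxymethoxy)phenyl](hydroxy)methyl}-5-{[tert-butyl(diphenyl)silyl]oxymethyl}-3-(methoxymethoxy)phenol, via aryllithium 10 (not isolated)
Conditions: 9 (2.2 equiv), n-BuLi, THF, −78 °C; then 7, −78 to 0 °C; aq NH4Cl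
Reagents that add atoms: none
Why: Bromine–lithium exchange followed by 1,2-addition to the aldehyde (the first equivalent of aryllithium only removes the phenol proton) gives the ortho-hydroxybenzhydrol, whose racemic carbinol centre is irrelevant because it becomes planar in step 14.

Step 8
Reactants: 11 racemic 2-{[3,5-bis(methoxymethoxy)phenyl](hydroxy)methyl}-5-{[tert-butyl(diphenyl)silyl]oxymethyl}-3-(methoxymethoxy)phenol
Product: 12 racemic 2-{[3,5-bis(methoxymethoxy)phenyl](4-methylbenzenesulfonyl)methyl}-5-{[tert-butyl(diphenyl)silyl]oxymethyl}-3-(methoxymethoxy)phenol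
Conditions: p-TolSO2H (1.5 equiv), CH2Cl2, rt
Reagents that add atoms: p-toluenesulfinic acid, Cc1ccc(cc1)S(=O)O
Why: SN1-type substitution through the benzylic cation/ortho-quinone methide, strongly stabilised by the ortho-OH and ortho-OMOM groups, is trapped at sulfur by sulfinate to give a stable, storable quinone methide precursor.

Step 9
Reactants: 13 4-hydroxybenzaldehyde
Product: 14 4-(methoxymethoxy)benzaldehyde
Conditions: MOMCl, i-Pr2NEt, CH2Cl2, 0 °C to rt
Reagents that add atoms: chloromethyl methyl ether (MOMCl), COCCl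
Why: Williamson-type O-alkylation masks the ring B phenol with a base-stable group, which is essential because a free or base-labile 4-oxygen would expel the sulfide as a para-quinone methide in step 14.

Step 10
Reactants: 14 4-(methoxymethoxy)benzaldehyde
Product: 15 [4-(methoxymethoxy)phenyl]methanol
Conditions: NaBH4, MeOH, 0 °C
Reagents that add atoms: none
Why: Borohydride reduction of an aryl aldehyde to the benzylic alcohol is quantitative and leaves the MOM ether intact.

Step 11
Reactants: 15 [4-(methoxymethoxy)phenyl]methanol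
Product: 16 1-(bromomethyl)-4-(methoxymethoxy)benzene
Conditions: CBr4, PPh3, CH2Cl2, 0 °C; used at once
Reagents that add atoms: carbon tetrabromide, BrC(Br)(Br)Br
Why: The Appel reaction converts the benzylic alcohol into the bromide under neutral conditions that spare the MOM ether.

Step 12
Reactants: 17 (R)-limonene
Product: 18 (1R,4R,5R)-4,7,7-trimethyl-6-thiabicyclo[3.2.1]octane (isothiocineole)
Conditions: S8, γ-terpinene, neat, 110 °C, 16 h; distillation
Reagents that add atoms: sulfur (S8), S1SSSSSSS1
Why: Radical double hydrothiolation (thiyl-radical addition across both alkenes with γ-terpinene as hydrogen-atom donor) retains the limonene stereocentre, which fixes the sulfur-bearing bridgehead because only the cis-bridged bicycle can close, while the methyl-bearing centre is set by hydrogen-atom delivery to the less hindered face.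

Step 13
Reactants: 18 (1R,4R,5R)-isothiocineole; 16 1-(bromomethyl)-4-(methoxymethoxy)benzene
Product: 19 (1R,4R,5R)-6-[4-(methoxymethoxy)benzyl]-4,7,7-trimethyl-6-thiabicyclo[3.2.1]octan-6-ium trifluoromethanesulfonate (single diastereomer at sulfur)
Conditions: LiOSO2CF3, CH2Cl2/H2O, rt
Reagents that add atoms: lithium trifluoromethanesulfonate, [Li+].[O-]S(=O)(=O)C(F)(F)F
Why: S-alkylation of the sulfide on its less hindered lone pair gives one sulfonium diastereomer, and exchange of bromide for the non-nucleophilic triflate prevents the reverse dealkylation.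

Step 14
Reactants: 12 racemic 2-{[3,5-bis(methoxymethoxy)phenyl](4-methylbenzenesulfonyl)methyl}-5-{[tert-butyl(diphenyl)silyl]oxymethyl}-3-(methoxymethoxy)phenol; 19 isothiocineole-derived 4-(methoxymethoxy)benzylsulfonium triflate
Product: 23 (2S,3S)-3-[3,5-bis(methoxymethoxy)phenyl]-6-{[tert-butyl(diphenyl)silyl]oxymethyl}-4-(methoxymethoxy)-2-[4-(methoxymethoxy)phenyl]-2,3-dihydro-1-benzofuran, via ortho-quinone methide 20 (not isolated), via sulfonium ylide 21 (not isolated), via betaine 22 (not isolated)
Conditions: 19 (1.3 equiv), Cs2CO3 (3 equiv), MeCN, −20 °C to rt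
Reagents that add atoms: none
Why: In this Michael-initiated ring closure (formal [4+1] annulation) Cs2CO3 releases the planar quinone methide from the racemic sulfone by 1,4-elimination and the ylide by deprotonation, the ylide carbon adds 1,4 to the methide carbon (C2–C3 bond) and the phenolate of the betaine displaces the sulfide in a 5-exo-tet SN2 step (O1–C2 bond); the rigid bicyclic sulfide exposes one face of the ylide and so fixes C2, and the anti approach that keeps the two aryl groups apart fixes C3 as trans.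

Step 15
Reactants: 23 (2S,3S)-silyl ether
Product: 24 [(2S,3S)-3-[3,5-bis(methoxymethoxy)phenyl]-4-(methoxymethoxy)-2-[4-(methoxymethoxy)phenyl]-2,3-dihydro-1-benzofuran-6-yl]methanol
Conditions: TBAF, THF, 0 °C to rt
Reagents that add atoms: none
Why: Fluoride-driven desilylation cleaves only the Si–O bond and leaves the MOM ethers and both benzylic stereocentres untouched.

Step 16
Reactants: 24 (2S,3S)-benzylic alcohol
Product: 25 (2S,3S)-3-[3,5-bis(methoxymethoxy)phenyl]-4-(methoxymethoxy)-2-[4-(methoxymethoxy)phenyl]-2,3-dihydro-1-benzofuran-6-carbaldehyde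
Conditions: MnO2 (excess), CH2Cl2, rt
Reagents that add atoms: none
Why: MnO2 oxidises the benzylic alcohol selectively to the aldehyde without over-oxidation and without dehydrogenating the dihydrofuran ring.

Step 17
Reactants: 25 (2S,3S)-tetra-MOM aldehyde
Product: 26 (2S,3S)-3-(3,5-dihydroxyphenyl)-4-hydroxy-2-(4-hydroxyphenyl)-2,3-dihydro-1-benzofuran-6-carbaldehyde
Conditions: 2 M aq HCl, MeOH/THF, 40 °C
Reagents that add atoms: none
Why: Acid-catalysed acetal hydrolysis removes all four MOM groups in one operation, and any reversible ionisation of the C2–O bond under these conditions can only return the more stable trans isomer because C3 is not touched.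

## Compound list

1 | methyl 3,5-dihydroxybenzoate | COC(=O)c1cc(O)cc(O)c1 | starting material
2 | methyl 3,5-bis(methoxymethoxy)benzoate | COCOc1cc(OCOC)cc(c1)C(=O)OC | intermediate
3 | [3,5-bis(methoxymethoxy)phenyl]methanol | COCOc1cc(CO)cc(OCOC)c1 | intermediate
4 | tert-butyl{[3,5-bis(methoxymethoxy)phenyl]methoxy}diphenylsilane | COCOc1cc(CO[Si](c2ccccc2)(c2ccccc2)C(C)(C)C)cc(OCOC)c1 | intermediate
5 | {4-{[tert-butyl(diphenyl)silyl]oxymethyl}-2,6-bis(methoxymethoxy)phenyl}lithium | [Li]c1c(OCOC)cc(CO[Si](c2ccccc2)(c2ccccc2)C(C)(C)C)cc1OCOC | intermediate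
6 | 4-{[tert-butyl(diphenyl)silyl]oxymethyl}-2,6-bis(methoxymethoxy)benzaldehyde | O=Cc1c(OCOC)cc(CO[Si](c2ccccc2)(c2ccccc2)C(C)(C)C)cc1OCOC | intermediate
7 | 4-{[tert-butyl(diphenyl)silyl]oxymethyl}-2-hydroxy-6-(methoxymethoxy)benzaldehyde | O=Cc1c(O)cc(CO[Si](c2ccccc2)(c2ccccc2)C(C)(C)C)cc1OCOC | intermediate
8 | 5-bromobenzene-1,3-diol | Oc1cc(O)cc(Br)c1 | starting material
9 | 1-bromo-3,5-bis(methoxymethoxy)benzene | COCOc1cc(Br)cc(OCOC)c1 | intermediate
10 | [3,5-bis(methoxymethoxy)phenyl]lithium | [Li]c1cc(OCOC)cc(OCOC)c1 | intermediate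
11 | racemic 2-{[3,5-bis(methoxymethoxy)phenyl](hydroxy)methyl}-5-{[tert-butyl(diphenyl)silyl]oxymethyl}-3-(methoxymethoxy)phenol | OC(c1cc(OCOC)cc(OCOC)c1)c1c(O)cc(CO[Si](c2ccccc2)(c2ccccc2)C(C)(C)C)cc1OCOC | intermediate
12 | racemic 2-{[3,5-bis(methoxymethoxy)phenyl](4-methylbenzenesulfonyl)methyl}-5-{[tert-butyl(diphenyl)silyl]oxymethyl}-3-(methoxymethoxy)phenol | Cc1ccc(cc1)S(=O)(=O)C(c1cc(OCOC)cc(OCOC)c1)c1c(O)cc(CO[Si](c2ccccc2)(c2ccccc2)C(C)(C)C)cc1OCOC | intermediate
13 | 4-hydroxybenzaldehyde | O=Cc1ccc(O)cc1 | starting material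
14 | 4-(methoxymethoxy)benzaldehyde | COCOc1ccc(C=O)cc1 | intermediate
15 | [4-(methoxymethoxy)phenyl]methanol | COCOc1ccc(CO)cc1 | intermediate
16 | 1-(bromomethyl)-4-(methoxymethoxy)benzene | COCOc1ccc(CBr)cc1 | intermediate
17 | (R)-limonene | CC1=CC[C@@H](CC1)C(C)=C | starting material
18 | (1R,4R,5R)-4,7,7-trimethyl-6-thiabicyclo[3.2.1]octane (isothiocineole; methyl group on the face opposite to the sulfur bridge) | C[C@@H]1CC[C@@H]2C[C@H]1SC2(C)C | intermediate
19 | (1R,4R,5R)-6-[4-(methoxymethoxy)benzyl]-4,7,7-trimethyl-6-thiabicyclo[3.2.1]octan-6-ium trifluoromethanesulfonate (one sulfur diastereomer, sulfur configuration as formed and not encoded) | C[C@@H]1CC[C@@H]2C[C@H]1[S+](Cc3ccc(OCOC)cc3)C2(C)C.[O-]S(=O)(=O)C(F)(F)F | intermediate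
20 | ortho-quinone methide: 6-{[3,5-bis(methoxymethoxy)phenyl]methylidene}-3-{[tert-butyl(diphenyl)silyl]oxymethyl}-5-(methoxymethoxy)cyclohexa-2,4-dien-1-one (alkene geometry not defined) | O=C1C=C(CO[Si](c2ccccc2)(c2ccccc2)C(C)(C)C)C=C(OCOC)C1=Cc3cc(OCOC)cc(OCOC)c3 | intermediate
21 | sulfonium ylide of 19 (benzylic carbanion on sulfur) | C[C@@H]1CC[C@@H]2C[C@H]1[S+]([CH-]c3ccc(OCOC)cc3)C2(C)C | intermediate
22 | betaine: Michael adduct of 21 and 20, a ring A phenolate carrying the sulfonium group on the future C2 (C3 as in 23, C2 inverts on closure) | C[C@@H]1CC[C@@H]2C[C@H]1[S+]([C@@H](c3ccc(OCOC)cc3)[C@@H](c3cc(OCOC)cc(OCOC)c3)c3c([O-])cc(CO[Si](c4ccccc4)(c4ccccc4)C(C)(C)C)cc3OCOC)C2(C)C | intermediate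
23 | (2S,3S)-3-[3,5-bis(methoxymethoxy)phenyl]-6-{[tert-butyl(diphenyl)silyl]oxymethyl}-4-(methoxymethoxy)-2-[4-(methoxymethoxy)phenyl]-2,3-dihydro-1-benzofuran (trans) | CC(C)(C)[Si](c1ccccc1)(c1ccccc1)OCc1cc(OCOC)c2c(c1)O[C@H](c1ccc(OCOC)cc1)[C@H]2c1cc(OCOC)cc(OCOC)c1 | intermediate
24 | [(2S,3S)-3-[3,5-bis(methoxymethoxy)phenyl]-4-(methoxymethoxy)-2-[4-(methoxymethoxy)phenyl]-2,3-dihydro-1-benzofuran-6-yl]methanol | OCc1cc(OCOC)c2c(c1)O[C@H](c1ccc(OCOC)cc1)[C@H]2c1cc(OCOC)cc(OCOC)c1 | intermediate
25 | (2S,3S)-3-[3,5-bis(methoxymethoxy)phenyl]-4-(methoxymethoxy)-2-[4-(methoxymethoxy)phenyl]-2,3-dihydro-1-benzofuran-6-carbaldehyde | O=Cc1cc(OCOC)c2c(c1)O[C@H](c1ccc(OCOC)cc1)[C@H]2c1cc(OCOC)cc(OCOC)c1 | intermediate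
26 | (2S,3S)-3-(3,5-dihydroxyphenyl)-4-hydroxy-2-(4-hydroxyphenyl)-2,3-dihydro-1-benzofuran-6-carbaldehyde | O=Cc1cc(O)c2c(c1)O[C@H](c1ccc(O)cc1)[C@H]2c1cc(O)cc(O)c1 | target

## Step count and risks

Total steps: 17. Longest linear sequence: 11 steps (steps 1, 2, 3, 4, 5, 7, 8, 14, 15, 16, 17, from compound 1 to compound 26).

Most likely to fail, first: step 14. The face selectivity of a chiral benzylic ylide towards a hindered, electron-rich ortho-quinone methide is the least precedented point, and dr or ee may be insufficient. The fallback replaces asymmetric induction by resolution and sets out from 12 (together with bromide 16). Bromide 16 is treated with dimethyl sulfide and LiOSO2CF3 in CH2Cl2/H2O to give [4-(methoxymethoxy)benzyl]dimethylsulfonium trifluoromethanesulfonate F1. F1 and 12 with Cs2CO3 in MeCN undergo the same Michael addition and SN2 closure to give the racemic trans-dihydrobenzofuran F2. Preparative chiral SFC on an amylose tris(3,5-dimethylphenylcarbamate) phase separates the enantiomers, and the 2S,3S enantiomer is 23, where the route resumes.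

Second: step 5. The hydrolysis may run on to the diol or erode the silyl ether. The fallback replaces selective deprotection by selective protection and sets out from 6. Prolonged treatment with 3 M aq HCl/THF at 40 °C removes both aryl MOM groups to give 4-{[tert-butyl(diphenyl)silyl]oxymethyl}-2,6-dihydroxybenzaldehyde F3. One equivalent of MOMCl with i-Pr2NEt in CH2Cl2 at 0 °C then alkylates only one hydroxyl, because the other is hydrogen-bonded to the aldehyde, and returns to 7.

Third: step 8. Sulfinic acid may cleave MOM ethers, or the quinone methide may oligomerise before it is trapped. The fallback avoids acid altogether and sets out from 11. Boc2O (1.05 equiv) with catalytic 4-(dimethylamino)pyridine in CH2Cl2 at 0 °C acylates the phenol to give the aryl tert-butyl carbonate F4. F4 and 19 are treated with t-BuOK in THF from −78 to 0 °C: the benzylic alkoxide takes over the Boc group, the phenoxide expels tert-butyl carbonate to give quinone methide 20, and the ylide 21 formed in the same flask intercepts it, so the route is rejoined at 23.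

Further compounds

F1 | step 14 | [4-(methoxymethoxy)benzyl]dimethylsulfonium trifluoromethanesulfonate | COCOc1ccc(C[S+](C)C)cc1.[O-]S(=O)(=O)C(F)(F)F
F2 | step 14 | racemic trans-3-[3,5-bis(methoxymethoxy)phenyl]-6-{[tert-butyl(diphenyl)silyl]oxymethyl}-4-(methoxymethoxy)-2-[4-(methoxymethoxy)phenyl]-2,3-dihydro-1-benzofuran (1:1 mixture of 23 and its 2R,3R enantiomer) | CC(C)(C)[Si](c1ccccc1)(c1ccccc1)OCc1cc(OCOC)c2c(c1)O[C@H](c1ccc(OCOC)cc1)[C@H]2c1cc(OCOC)cc(OCOC)c1.CC(C)(C)[Si](c1ccccc1)(c1ccccc1)OCc1cc(OCOC)c2c(c1)O[C@@H](c1ccc(OCOC)cc1)[C@@H]2c1cc(OCOC)cc(OCOC)c1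
F3 | step 5 | 4-{[tert-butyl(diphenyl)silyl]oxymethyl}-2,6-dihydroxybenzaldehyde | O=Cc1c(O)cc(CO[Si](c2ccccc2)(c2ccccc2)C(C)(C)C)cc1O
F4 | step 8 | racemic 2-{[3,5-bis(methoxymethoxy)phenyl](hydroxy)methyl}-5-{[tert-butyl(diphenyl)silyl]oxymethyl}-3-(methoxymethoxy)phenyl tert-butyl carbonate | OC(c1cc(OCOC)cc(OCOC)c1)c1c(OC(=O)OC(C)(C)C)cc(CO[Si](c2ccccc2)(c2ccccc2)C(C)(C)C)cc1OCOC
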